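## Structural features

Maackiaflavanone A is a (2S)-flavanone in which ring A is fused through C4a–C8a to the dihydropyranone ring C and C2 carries ring B, itself fused across C4'–C5' to a 2,2-dimethyl-2H-pyran, so that the C2 substituent is a 7-hydroxy-2,2-dimethyl-2H-chromen-6-yl group with a free hydroxyl (C2'–OH) next to the point of attachment. Ring A has a phloroglucinol oxygen pattern (O1 at C8a, a hydrogen-bonded hydroxyl at C5, a methyl ether at C7) and a prenyl group at C8, between O1 and the methoxy group; only C6 is unsubstituted. C2 is the only stereocentre and has no stereogenic neighbour; it is benzylic, bonded to O1 and β to the C4 carbonyl, so retro-oxa-Michael opening to the 2'-hydroxychalcone erases it under base, heat or Lewis acid, the more easily because ring B is electron-rich and carries an ortho hydroxyl. The fragile groups are the prenyl double bond and the chromene C3=C4 double bond (acid, electrophiles, hydrogenation) and the free phenols. Once the C5 hydroxyl is free, an opened ring C could also re-close through the C5 oxygen, which would move the prenyl group from C8 to C6. The real difficulties are therefore three: placing the prenyl group at C8 rather than C6 while telling the C5 and C7 oxygens apart, building the linear rather than the angular chromene on ring B, and creating and keeping the C2 configuration. The key step exploits the ortho relationship of C4a and C8a on ring A: one carries the acyl carbon C4 and the other the ether oxygen O1, which is the pair of substituents that an aryne takes up when it inserts into the C–O bond of a carboxylate. Because C4a lies next to the oxygenated C5 and C8a next to the prenylated C8, polarisation of the aryne by the C5 oxygen puts O1 beside the prenyl group.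

## Logic of the disconnections

31 to 30. The bond cut is the O–CH2 bond of the acetal on the ring B oxygen (C2'–O). It is cut last because this phenol must stay masked throughout: free, it would add to the aryne, and as a phenoxide it would help break C2–O1. The precursor gained has no free ring B phenol. The forward step must cleave the acetal mildly enough to leave both alkenes and C2 untouched.

30 to 29. The O–CH3 bond of the C5 ether is cut. The methyl group is kept until here because it lets ring A come from a symmetrical phenol and because an alkoxy group at C5 is the control element of the key step. The gain is that the C5 and C7 oxygens never have to be distinguished by protection. The forward step must tell the two methyl ethers apart through chelation to C4=O alone, without opening ring C.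

29 to 28. O1–C2 is cut. This removes ring C and the only stereocentre and leaves an achiral, isolable compound with a single free phenol, so the direction of closure is not in question. The forward step must be a catalyst-controlled 6-endo-trig oxa-Michael addition to the Si face of the β-carbon, run under conditions that do not let the product re-open.

28 to 13 and 23. O1–C8a and C4–C4a are cut together. This splits the molecule into two halves of similar size, each four or five steps from commercial material, and reduces ring A to an aryne. The forward step must add oxygen at the aryne carbon next to the prenylated carbon, acylate the aryl anion rather than protonate it, and leave ring C open in that flask. For the last two reasons 23 enters as its anhydrous caesium salt 24.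

13 to 11 to 6 to 2 to 1. The cuts are the S–O bond of the triflate (with a carbamate in its place), the C8–CH2 bond to the prenyl group, and the C4a–Si bond. Each is cut because it can be made by ortho-metalation directed by the same carbamate. Since 1 is symmetrical, the first metalation has one outcome and the second has one position left. The gain is a commodity phenol. The forward sequence must introduce silicon before the prenyl group, so that no benzylic-allylic CH2 is present in either lithiation. It also needs a carbamate that base alone removes (the N-isopropyl carbamate, by E1cB), because the ortho-prenyl phenol would cyclise under acid.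

23 to 21 and 22. The aryl–alkenyl bond (the future C1'–C2 bond) is cut. A Heck coupling can install the whole three-carbon acid in one operation from a commodity alkene. The forward step needs insertion into 22 rather than into the chromene double bond, and E geometry.

21 to 19 to 18 to 17. The chromene C3=C4 double bond is traced back to the C4 alcohol and then the C4 ketone, and the acetal O–CH2 bond on the C7 oxygen is cut. A chromanone is far easier to make regioselectively than a chromene. The forward steps must protect before reducing (the free para-hydroxy ketone resists hydride) and must dehydrate without acid.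

17 to 14 and 15. The aryl–acyl bond and the O1–C2 bond of the chromanone are cut (Friedel–Crafts acylation, then oxa-Michael closure). The bromine of 14 blocks one activated position and marks the carbon that later carries the side chain, so the linear ring fusion is dictated. The forward step must acylate at the one open position para to a hydroxyl.

## Other disconnections considered

Alternative 1: The cut takes ring C apart at C4a–C4, C4–C3 and O1–C2, and the C2 stereocentre is left to a later enantioselective reduction of C2=C3.
- **Fragments:** C4 becomes carbon monoxide A3, C2 and C3 become the two carbons of the ring B alkyne A2 (6-ethynyl-7-(methoxymethoxy)-2,2-dimethyl-2H-chromene), and ring A becomes the symmetrical iodoresorcinol A1 (2-iodo-5-methoxybenzene-1,3-diol).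
- **Forward key step:** PdCl2(PPh3)2 in a secondary amine would couple A1, A3 and A2 and close the acyclic intermediate 6-endo to the flavone A4 (5-hydroxy-7-methoxy-2-[7-(methoxymethoxy)-2,2-dimethyl-2H-chromen-6-yl]-4H-chromen-4-one).
- **In its favour:** three simple components meet in one flask; A1 is symmetrical, so either hydroxyl gives the same ring; the C5 hydroxyl is free from the start, so no ether cleavage is needed; A4 is achiral and robust.
- **Against it here:** A4 has no substituent at C8. The prenyl group would have to be added to a 5-hydroxy-7-methoxyflavone with both C6 and C8 open (O-prenylation of the chelated hydroxyl and Claisen–Cope migration: two more steps and a C6/C8 question). Building it into A1 instead makes the two hydroxyls different and the direction of closure ambiguous, which is the problem the aryne route avoids. The reduction must then deliver hydride enantioselectively to C2 of an electron-rich, chelated 2-arylchromone beside two other alkenes; a chiral bisphosphine–CuH catalyst is chemoselective in principle but better established for 2-alkylchromones. A competing 5-exo closure to an aurone is also possible.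
- **Comparison:** On structure, the chosen plan fixes the C8 prenyl group by construction and Alternative 1 does not. On mechanism, Alternative 1 creates C2 by irreversible hydride delivery to a configurationally inert flavone, whereas the chosen plan uses a reversible oxa-Michael addition. On that point, and in needing neither the C5 demethylation nor a silyl triflate, Alternative 1 is the equal or the better. On step count the two are about level once the prenylation is included, but Alternative 1 then has two uncertain operations (prenyl regiochemistry, asymmetric reduction) where the chosen plan has one after its key step.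

Alternative 2: The cut is made at C3–C4 and O1–C2, so ring C arises from a [4+2] cycloaddition between a ring A heterodiene (O1–C8a–C4a–C4) and the C2=C3 bond of a ring B styrene.
- **Forward key step:** a confined chiral imidodiphosphorimidate Brønsted acid would turn the salicylaldehyde A5 (2-hydroxy-4,6-dimethoxy-3-prenylbenzaldehyde) and the orthoester A6 (trimethyl orthoformate) into a cationic ortho-quinone methide equivalent. The styrene A7 (tert-butyl[(6-ethenyl-2,2-dimethyl-2H-chromen-7-yl)oxy]dimethylsilane) would trap it to give the 2,4-cis flavan A8, (2S,4S).
- **In its favour:** C2 is set in the bond-forming event under catalyst control; the assembly is convergent; the prenyl group has a fixed position in A5; no chalcone is ever formed, so there is no racemic background closure.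
- **Against it here:** a strongly acidic catalyst and cationic intermediates must coexist with the prenyl group and with the chromene double bond of A7, which is itself an electron-rich styrene-type alkene and a second possible 2π partner. The ortho-silyloxy group crowds the reacting vinyl group inside a confined catalyst. A8 is at the wrong oxidation level: its C4 methyl ether, a doubly activated benzylic ether, must be hydrolysed and oxidised to the ketone before the C5 demethylation and the desilylation.
- **Comparison:** On structure, both plans fix the prenyl position by construction. On mechanism, Alternative 2 is the equal or the better for enantiocontrol at C2, because its stereo-determining step is irreversible; its cationic manifold is, however, less compatible with the two alkenes than the anionic aryne insertion. On step economy the chosen plan is shorter: four steps follow the key step of Alternative 2 against three, and A5 and A7 each need extra operations.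

Alternative 3: The cut removes ring A: C4a–C5 and C8–C8a are disconnected, so rings C and B, with C2 already in place, form the dienophile and ring A is assembled from an acyclic diene.
- **Forward key step:** the dihydropyranone A9 ((2S)-2-[7-(methoxymethoxy)-2,2-dimethyl-2H-chromen-6-yl]-5-(phenylsulfinyl)-2,3-dihydro-4H-pyran-4-one, configuration at sulfur immaterial) would be heated with the diene A10 ([(1,3-dimethoxy-7-methylocta-1,3,6-trien-1-yl)oxy]trimethylsilane). The prenyl-bearing diene terminus bonds to the β-carbon of the enone (C8–C8a) and the ketene acetal carbon to the sulfinyl-bearing carbon (C5–C4a). Loss of the sulfinyl group as its sulfenic acid and of one methoxy group aromatises ring A to A11, the same compound as 30.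
- **In its favour:** the whole ring A pattern (free 5-OH, 7-OMe, 8-prenyl) is written into an acyclic diene, so there is no arene regiochemistry and no ether cleavage. C2 can be set early by an asymmetric hetero-Diels–Alder reaction, a reaction type with strong precedent for high enantioselectivity; on both points the alternative is the better.
- **Against it here:** the stereocentre must be carried through the functionalisation of the enone at C5 (halogenation, thiolation, oxidation) and a thermal cycloaddition–elimination. A10 has a substituent on its reacting terminus, so it is hindered, hydrolytically labile, and its geometry must be controlled. The sulfenic acid set free can add to the alkenes of the product. The sequence is essentially linear from the ring B building block.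
- **Comparison:** On structure, Alternative 3 places the ring A substituents at least as securely and reaches 30 without demethylation. On mechanism, it swaps the reversible asymmetric oxa-Michael step for a pre-set stereocentre that is exposed at every later stage. On step economy the chosen plan has the shorter longest linear sequence (nine steps against roughly twelve to fourteen) and two branches of similar length.

Key step: step 10

Remarks on the chemistry:
- Flavanone numbering (O1, C2–C4, C4a, C5–C8, C8a; primed locants for ring B) is used for the target and, by anticipation, for its precursors. Prenyl = 3-methylbut-2-en-1-yl, TMS = trimethylsilyl, TBS = tert-butyldimethylsilyl, MOM = methoxymethyl.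
- The target's stereodescriptor corresponds to (2S).
- The coupling partners 13 and 23 and the product 28 are consistent in connectivity with the target; the only change to a partner is that 23 reacts as its anhydrous caesium salt 24.
- The catalyst of step 11 is used as the pseudoenantiomer that gives the (2S) product.

Step 1
Reactants: 1 3,5-dimethoxyphenol
Product: 2 3,5-dimethoxyphenyl N-isopropylcarbamate
Conditions: i-PrNCO, Et3N (cat.), CH2Cl2, rt
Reagents that add atoms: isopropyl isocyanate, CC(C)N=C=O
Why: Amine-catalysed addition of the phenol to the isocyanate (carbamoylation); the N-monoalkyl carbamate is chosen because it directs ortho-metalation after in situ N-silylation and is later removed by base alone.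

Step 2
Reactants: 2 3,5-dimethoxyphenyl N-isopropylcarbamate
Product: 6 3,5-dimethoxy-2-(trimethylsilyl)phenyl N-isopropylcarbamate, via N-TMS carbamate 3 (not isolated), via aryllithium 4 (not isolated), via N-TMS C-silyl carbamate 5 (not isolated)
Conditions: TMSOTf, TMEDA, Et2O, 0 °C to rt; n-BuLi, TMEDA, −78 °C; TMSCl, −78 °C to rt; aq. NaHSO4
Reagents that add atoms: chlorotrimethylsilane, C[Si](C)(C)Cl
Why: Directed ortho-metalation: the carbamate, N-silylated in situ as its labile N-TMS derivative, is the strongest director on the ring and, reinforced by the neighbouring methoxy group, makes the two equivalent positions between carbamate and methoxy the kinetic site in preference to the position between the two methoxy groups; C-silylation of 4 and hydrolysis of the N–Si bond of 5 on acidic work-up should give 6.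

Step 3
Reactants: 6 3,5-dimethoxy-2-(trimethylsilyl)phenyl N-isopropylcarbamate
Product: 11 3,5-dimethoxy-6-prenyl-2-(trimethylsilyl)phenyl N-isopropylcarbamate, via N-TBS C-silyl carbamate 7 (not isolated), via aryllithium 8 (not isolated), via arylcopper 9 (not isolated), via N-TBS prenyl carbamate 10 (not isolated)
Conditions: TBSOTf, TMEDA, Et2O, 0 °C to rt; n-BuLi, TMEDA, −78 °C; CuBr·SMe2, THF, −78 to −40 °C; prenyl bromide, −78 °C to rt; aq. NH4Cl/MeOH
Reagents that add atoms: prenyl bromide (1-bromo-3-methylbut-2-ene), CC(C)=CCBr
Why: Second directed ortho-metalation at the one remaining position flanked by carbamate and methoxy, with the sturdier N-TBS group as temporary nitrogen protection because this anion must survive warming; transmetalation to monovalent copper suppresses the anionic Fries shift and should give SN2 coupling at the primary carbon of prenyl bromide. Silicon goes in first so that no benzylic-allylic CH2 is present during either lithiation.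

Step 4
Reactants: 11 3,5-dimethoxy-6-prenyl-2-(trimethylsilyl)phenyl N-isopropylcarbamate
Product: 13 3,5-dimethoxy-6-prenyl-2-(trimethylsilyl)phenyl trifluoromethanesulfonate, via silyl phenol 12 (not isolated)
Conditions: DBU, Et2NH, MeCN, 40 °C; then PhNTf2, rt
Reagents that add atoms: N-phenylbis(trifluoromethanesulfonimide), O=S(=O)(N(c1ccccc1)S(=O)(=O)C(F)(F)F)C(F)(F)F
Why: E1cB cleavage of the N–H carbamate (loss of isopropyl isocyanate, trapped by Et2NH) is indifferent to the two ortho substituents, and the phenoxide of 12 is sulfonylated in the same flask; the acid-sensitive ortho-prenyl phenol is never isolated or exposed to acid.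

Step 5
Reactants: 14 4-bromoresorcinol (4-bromobenzene-1,3-diol); 15 3-methylbut-2-enoic acid
Product: 17 6-bromo-7-hydroxy-2,2-dimethylchroman-4-one, via aryl enone 16 (not isolated)
Conditions: P2O5, MeSO3H, 70 °C
Reagents that add atoms: none
Why: Friedel–Crafts acylation at the only unhindered activated position of 14 (para to one hydroxyl, ortho to the other), then 6-endo-trig oxa-Michael closure of the ortho hydroxyl onto the enone of 16; the bromine thus ends at C6 beside the free C7 hydroxyl, which fixes the linear ring fusion.

Step 6
Reactants: 17 6-bromo-7-hydroxy-2,2-dimethylchroman-4-one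
Product: 18 6-bromo-7-(methoxymethoxy)-2,2-dimethylchroman-4-one
Conditions: MOMCl, i-Pr2NEt, CH2Cl2, 0 °C to rt
Reagents that add atoms: chloromethyl methyl ether, COCCl
Why: O-Alkylation of the acidic para-acyl phenol; the MOM ether should survive hydride, base, palladium and fluoride and is removed only in the last step.

Step 7
Reactants: 18 6-bromo-7-(methoxymethoxy)-2,2-dimethylchroman-4-one
Product: 19 racemic 6-bromo-7-(methoxymethoxy)-2,2-dimethylchroman-4-ol
Conditions: NaBH4, MeOH–THF, 0 °C to rt
Reagents that add atoms: none
Why: Hydride reduction of the aryl ketone, possible once the phenol is capped; the C4 stereocentre is destroyed in step 8, so the racemate is used.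

Step 8
Reactants: 19 racemic 6-bromo-7-(methoxymethoxy)-2,2-dimethylchroman-4-ol
Product: 21 6-bromo-7-(methoxymethoxy)-2,2-dimethyl-2H-chromene, via benzylic mesylate 20 (not isolated)
Conditions: MsCl, Et3N, CH2Cl2, 0 °C; then DBU, rt
Reagents that add atoms: none
Why: Sulfonylation of a benzylic alcohol para to an alkoxy group gives a readily ionised mesylate that eliminates to the conjugated chromene under basic conditions, which spare the MOM ether.

Step 9
Reactants: 21 6-bromo-7-(methoxymethoxy)-2,2-dimethyl-2H-chromene; 22 acrylic acid
Product: 23 (E)-3-[7-(methoxymethoxy)-2,2-dimethyl-2H-chromen-6-yl]prop-2-enoic acid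
Conditions: Pd(OAc)2 (5 mol%), P(o-tol)3 (10 mol%), Et3N, DMF, 100 °C
Reagents that add atoms: none
Why: Mizoroki–Heck reaction: oxidative addition of zerovalent palladium (formed in situ) to the aryl bromide, insertion of the acrylate and β-hydride elimination should give the E acid directly; the acrylate inserts far faster than the cis-disubstituted chromene alkene.

Step 10
Reactants: 13 3,5-dimethoxy-6-prenyl-2-(trimethylsilyl)phenyl trifluoromethanesulfonate; 23 (E)-3-[7-(methoxymethoxy)-2,2-dimethyl-2H-chromen-6-yl]prop-2-enoic acid
Product: 28 (E)-1-[2-hydroxy-4,6-dimethoxy-3-prenylphenyl]-3-[7-(methoxymethoxy)-2,2-dimethyl-2H-chromen-6-yl]prop-2-en-1-one, via caesium carboxylate 24 (not isolated), via aryne 25 (not isolated), via aryl anion 26 (not isolated), via benzoxetene alkoxide 27 (not isolated)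
Conditions: 23, Cs2CO3 (0.5 equiv), MeOH, rt, then PhMe azeotrope; 13 (1.3 equiv), CsF (3 equiv), 18-crown-6 (0.3 equiv), THF, 50 °C; AcOH, 0 °C
Reagents that add atoms: none
Why: Fluoride attacks silicon of 13 and triflate leaves, giving aryne 25. The carboxylate oxygen of 24 should add at the aryne carbon remote from the adjacent methoxy group (future C8a), because the inductively withdrawing C5 oxygen distorts the triple bond and stabilises the carbanion developing at C4a; the prenyl group beside C8a and the second, more distant methoxy group oppose this only weakly. Aryl anion 26 then attacks its own ester carbonyl (4-exo-trig) to give the four-membered alkoxide 27, which opens to the chelated ortho-acyl phenoxide, so O1–C8a and C4–C4a are formed and no ring remains closed in the product. The closest known reaction type is the insertion of arynes from ortho-silylaryl triflates into the C–O bond of carboxylic acids, cinnamic acids included. No stereocentre is formed and the E alkene is carried through unchanged. Using the dry caesium salt in an aprotic medium removes the proton source that would quench 26 to an aryl ester, and it also denies the product phenoxide the proton relay needed for racemic closure of ring C; the cold acetic acid quench then releases 28.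

Step 11
Reactants: 28 (E)-1-[2-hydroxy-4,6-dimethoxy-3-prenylphenyl]-3-[7-(methoxymethoxy)-2,2-dimethyl-2H-chromen-6-yl]prop-2-en-1-one
Product: 29 (2S)-5,7-dimethoxy-2-[7-(methoxymethoxy)-2,2-dimethyl-2H-chromen-6-yl]-8-prenylchroman-4-one
Conditions: quinidine- or quinine-derived 3,5-bis(trifluoromethyl)phenyl thiourea (9-amino-9-deoxy-epi series, 20 mol%; pseudoenantiomer chosen for the (2S)-flavanone), PhMe, 0 °C
Reagents that add atoms: none
Why: Catalytic asymmetric intramolecular oxa-Michael addition (6-endo-trig): the quinuclidine nitrogen engages the 2'-OH as a general base while the thiourea hydrogen-bonds to the enone carbonyl, and within this assembly the phenol oxygen should add to the Si face of the β-carbon, creating C2 as (S). Only one phenol is free, so the ring can close in one direction only; low temperature and the absence of stronger base hold back the retro-reaction.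

Step 12
Reactants: 29 (2S)-5,7-dimethoxy-2-[7-(methoxymethoxy)-2,2-dimethyl-2H-chromen-6-yl]-8-prenylchroman-4-one
Product: 30 (2S)-5-hydroxy-7-methoxy-2-[7-(methoxymethoxy)-2,2-dimethyl-2H-chromen-6-yl]-8-prenylchroman-4-one
Conditions: MgI2·OEt2 (2.5 equiv), PhMe–Et2O, 50 °C; then cold pH 6 buffer
Reagents that add atoms: none
Why: Chelation-controlled ether cleavage: magnesium binds the C4 carbonyl and the peri C5 ether oxygen and iodide removes the methyl group by SN2, while the C7 ether cannot chelate and the alkenes are inert to this mild Lewis acid. The ring B oxygen is still a MOM ether, so no ortho-phenoxide can assist C2–O1 cleavage and C2 should be retained.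

Step 13
Reactants: 30 (2S)-5-hydroxy-7-methoxy-2-[7-(methoxymethoxy)-2,2-dimethyl-2H-chromen-6-yl]-8-prenylchroman-4-one
Product: 31 maackiaflavanone A, (2S)-5-hydroxy-2-(7-hydroxy-2,2-dimethyl-2H-chromen-6-yl)-7-methoxy-8-prenylchroman-4-one
Conditions: HCl (3 M aq.), MeOH–THF, 35 °C
Reagents that add atoms: none
Why: Acid-catalysed acetal exchange with methanol frees the ring B phenol; no free hydroxyl stands ortho to the prenyl group, so acid-induced chroman formation is impossible, and the low temperature and short exposure should leave the chromene and C2 intact.

Compound list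

1 | 3,5-dimethoxyphenol | COc1cc(O)cc(OC)c1 | starting material
2 | 3,5-dimethoxyphenyl N-isopropylcarbamate | COc1cc(OC)cc(OC(=O)NC(C)C)c1 | intermediate
3 | 3,5-dimethoxyphenyl N-isopropyl-N-(trimethylsilyl)carbamate | COc1cc(OC)cc(OC(=O)N(C(C)C)[Si](C)(C)C)c1 | intermediate (not isolated)
4 | 2-lithio-3,5-dimethoxyphenyl N-isopropyl-N-(trimethylsilyl)carbamate | COc1cc(OC)c([Li])c(OC(=O)N(C(C)C)[Si](C)(C)C)c1 | intermediate (not isolated)
5 | 3,5-dimethoxy-2-(trimethylsilyl)phenyl N-isopropyl-N-(trimethylsilyl)carbamate | COc1cc(OC)c([Si](C)(C)C)c(OC(=O)N(C(C)C)[Si](C)(C)C)c1 | intermediate (not isolated)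
6 | 3,5-dimethoxy-2-(trimethylsilyl)phenyl N-isopropylcarbamate | COc1cc(OC)c([Si](C)(C)C)c(OC(=O)NC(C)C)c1 | intermediate
7 | 3,5-dimethoxy-2-(trimethylsilyl)phenyl N-(tert-butyldimethylsilyl)-N-isopropylcarbamate | COc1cc(OC)c([Si](C)(C)C)c(OC(=O)N(C(C)C)[Si](C)(C)C(C)(C)C)c1 | intermediate (not isolated)
8 | 6-lithio-3,5-dimethoxy-2-(trimethylsilyl)phenyl N-(tert-butyldimethylsilyl)-N-isopropylcarbamate | COc1cc(OC)c([Si](C)(C)C)c(OC(=O)N(C(C)C)[Si](C)(C)C(C)(C)C)c1[Li] | intermediate (not isolated)
9 | arylcopper corresponding to 8 (copper in place of lithium, as its LiBr complex) | COc1cc(OC)c([Si](C)(C)C)c(OC(=O)N(C(C)C)[Si](C)(C)C(C)(C)C)c1[Cu] | intermediate (not isolated)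
10 | 3,5-dimethoxy-6-prenyl-2-(trimethylsilyl)phenyl N-(tert-butyldimethylsilyl)-N-isopropylcarbamate | COc1cc(OC)c([Si](C)(C)C)c(OC(=O)N(C(C)C)[Si](C)(C)C(C)(C)C)c1CC=C(C)C | intermediate (not isolated)
11 | 3,5-dimethoxy-6-prenyl-2-(trimethylsilyl)phenyl N-isopropylcarbamate | COc1cc(OC)c([Si](C)(C)C)c(OC(=O)NC(C)C)c1CC=C(C)C | intermediate
12 | 3,5-dimethoxy-6-prenyl-2-(trimethylsilyl)phenol (as its DBU-H phenoxide) | COc1cc(OC)c([Si](C)(C)C)c(O)c1CC=C(C)C | intermediate (not isolated)
13 | 3,5-dimethoxy-6-prenyl-2-(trimethylsilyl)phenyl trifluoromethanesulfonate | COc1cc(OC)c([Si](C)(C)C)c(OS(=O)(=O)C(F)(F)F)c1CC=C(C)C | intermediate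
14 | 4-bromoresorcinol (4-bromobenzene-1,3-diol) | Oc1ccc(Br)c(O)c1 | starting material
15 | 3-methylbut-2-enoic acid | CC(C)=CC(=O)O | starting material
16 | 1-(5-bromo-2,4-dihydroxyphenyl)-3-methylbut-2-en-1-one | CC(C)=CC(=O)c1cc(Br)c(O)cc1O | intermediate (not isolated)
17 | 6-bromo-7-hydroxy-2,2-dimethylchroman-4-one | CC1(C)CC(=O)c2cc(Br)c(O)cc2O1 | intermediate
18 | 6-bromo-7-(methoxymethoxy)-2,2-dimethylchroman-4-one | CC1(C)CC(=O)c2cc(Br)c(OCOC)cc2O1 | intermediate
19 | racemic 6-bromo-7-(methoxymethoxy)-2,2-dimethylchroman-4-ol | CC1(C)CC(O)c2cc(Br)c(OCOC)cc2O1 | intermediate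
20 | racemic 6-bromo-7-(methoxymethoxy)-2,2-dimethylchroman-4-yl methanesulfonate | CC1(C)CC(OS(C)(=O)=O)c2cc(Br)c(OCOC)cc2O1 | intermediate (not isolated)
21 | 6-bromo-7-(methoxymethoxy)-2,2-dimethyl-2H-chromene | CC1(C)C=Cc2cc(Br)c(OCOC)cc2O1 | intermediate
22 | acrylic acid | C=CC(=O)O | starting material
23 | (E)-3-[7-(methoxymethoxy)-2,2-dimethyl-2H-chromen-6-yl]prop-2-enoic acid | OC(=O)/C=C/c1cc2c(cc1OCOC)OC(C)(C)C=C2 | intermediate
24 | caesium (E)-3-[7-(methoxymethoxy)-2,2-dimethyl-2H-chromen-6-yl]prop-2-enoate | [Cs+].[O-]C(=O)/C=C/c1cc2c(cc1OCOC)OC(C)(C)C=C2 | intermediate (not isolated)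
25 | 1,2-didehydro-3,5-dimethoxy-6-prenylbenzene (the ring A aryne) | COC1=C(CC=C(C)C)C#CC(OC)=C1 | intermediate (not isolated)
26 | caesium 2-{[(E)-3-(7-(methoxymethoxy)-2,2-dimethyl-2H-chromen-6-yl)prop-2-enoyl]oxy}-4,6-dimethoxy-3-prenylbenzen-1-ide (anion at the carbon between the ester oxygen and a methoxy group) | [Cs+].COc1cc(OC)[c-]c(OC(=O)/C=C/c2cc3c(cc2OCOC)OC(C)(C)C=C3)c1CC=C(C)C | intermediate (not isolated)
27 | caesium 2H-benzoxet-2-olate formed from 26 (four-membered ring O–C(O−)(alkenyl) spanning the two former aryne carbons) | [Cs+].COc1cc(OC)c2c(c1CC=C(C)C)OC2([O-])/C=C/c1cc3c(cc1OCOC)OC(C)(C)C=C3 | intermediate (not isolated)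
28 | (E)-1-[2-hydroxy-4,6-dimethoxy-3-prenylphenyl]-3-[7-(methoxymethoxy)-2,2-dimethyl-2H-chromen-6-yl]prop-2-en-1-one | COc1cc(OC)c(C(=O)/C=C/c2cc3c(cc2OCOC)OC(C)(C)C=C3)c(O)c1CC=C(C)C | intermediate
29 | (2S)-5,7-dimethoxy-2-[7-(methoxymethoxy)-2,2-dimethyl-2H-chromen-6-yl]-8-prenylchroman-4-one | COc1cc(OC)c2c(c1CC=C(C)C)O[C@H](c1cc3c(cc1OCOC)OC(C)(C)C=C3)CC2=O | intermediate
30 | (2S)-5-hydroxy-7-methoxy-2-[7-(methoxymethoxy)-2,2-dimethyl-2H-chromen-6-yl]-8-prenylchroman-4-one | COc1cc(O)c2c(c1CC=C(C)C)O[C@H](c1cc3c(cc1OCOC)OC(C)(C)C=C3)CC2=O | intermediate
31 | maackiaflavanone A, (2S)-5-hydroxy-2-(7-hydroxy-2,2-dimethyl-2H-chromen-6-yl)-7-methoxy-8-prenylchroman-4-one | COc1cc(O)c2c(c1CC=C(C)C)O[C@H](c1cc3c(cc1O)OC(C)(C)C=C3)CC2=O | target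

Total step count: 13. Longest linear sequence: 9 steps (steps 5 to 9, then 10 to 13); the ring A branch contributes steps 1 to 4.

Least certain steps

Step 10 (key step).
- **What may go wrong:** the carboxylate may add at the other aryne carbon, since the prenyl group crowds the intended site and the remote methoxy group slightly opposes the inductive control. The aryl anion may be protonated before the acyl shift if traces of water or methanol survive the drying, which ends at an aryl ester. The product phenoxide may close ring C in the flask, giving racemic material, or be arylated by a second aryne. Ene-type reaction of the aryne with the trisubstituted alkenes is a minor additional drain.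
- **Fallback (sets out from 2 and 23, returns at 28):** this builds C4–C4a by acylating an aryllithium, with the phenol oxygen already in place. Carbamate 2 is prenylated under the conditions of step 3 to give 3,5-dimethoxy-2-prenylphenyl N-isopropylcarbamate F1. Acid 23 is converted (1,1'-carbonyldiimidazole, MeNHOMe·HCl) into the Weinreb amide (E)-N-methoxy-N-methyl-3-[7-(methoxymethoxy)-2,2-dimethyl-2H-chromen-6-yl]prop-2-enamide F2. A second directed ortho-lithiation of F1 (in situ N-silylation, n-BuLi/TMEDA, −78 °C; ring metalation between carbamate and methoxy is kinetically preferred to lateral deprotonation) and acylation with F2 give the chalcone carbamate 2-[(E)-3-(7-(methoxymethoxy)-2,2-dimethyl-2H-chromen-6-yl)prop-2-enoyl]-3,5-dimethoxy-6-prenylphenyl N-isopropylcarbamate F3. DBU/Et2NH, as in step 4, releases 28.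

Step 11.
- **What may go wrong:** facial selectivity may be poor and turnover slow on this twisted, electron-rich enone with an ortho-substituted β-aryl group. The addition is reversible, so the catalyst may erode the configuration at long reaction times.
- **Fallback (sets out from 28, returns at 29):** resolution with recycling instead of asymmetric catalysis. Closure with NaOAc in refluxing EtOH gives the racemic flavanone rac-5,7-dimethoxy-2-[7-(methoxymethoxy)-2,2-dimethyl-2H-chromen-6-yl]-8-prenylchroman-4-one F4. Preparative chromatography on a chiral polysaccharide phase delivers 29. The (2R)-flavanone (2R)-5,7-dimethoxy-2-[7-(methoxymethoxy)-2,2-dimethyl-2H-chromen-6-yl]-8-prenylchroman-4-one F5 is re-opened with KOH in MeOH and returned to 28 on acidification.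

Step 12.
- **What may go wrong:** Lewis-acid-promoted opening of ring C may erode the C2 configuration, and once the C5 hydroxyl is free the ring may re-close through the other ortho oxygen (prenyl then formally at C6). The MOM ether may be lost early, and adventitious HI may add to the alkenes.
- **Fallback (sets out from 28, returns at 30):** the configuration is settled only after the Lewis-acid step. The racemic flavanone F4 (made as in the fallback for step 11) is demethylated with MgI2·OEt2 to the racemic 5-hydroxyflavanone rac-5-hydroxy-7-methoxy-2-[7-(methoxymethoxy)-2,2-dimethyl-2H-chromen-6-yl]-8-prenylchroman-4-one F6. F6 is resolved on a chiral stationary phase to give 30. The (2R)-5-hydroxyflavanone (2R)-5-hydroxy-7-methoxy-2-[7-(methoxymethoxy)-2,2-dimethyl-2H-chromen-6-yl]-8-prenylchroman-4-one F7 is discarded, because re-opening it would allow closure through either oxygen.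

Step 9.
- **What may go wrong:** oxidative addition to the electron-rich, ortho-alkoxy aryl bromide may be sluggish, and the chromene double bond may be arylated or the acrylic acid may oligomerise.
- **Fallback (sets out from 21, returns at 23):** bromine–lithium exchange (n-BuLi, THF, −78 °C) and formylation with DMF give 7-(methoxymethoxy)-2,2-dimethyl-2H-chromene-6-carbaldehyde F8. Knoevenagel–Doebner condensation with malonic acid (pyridine, piperidine, 90 °C) gives 23.

Step 3.
- **What may go wrong:** coupling may occur at the tertiary terminus of the allyl system (SN2′, giving the 1,1-dimethylallyl isomer), or metalation may occur between the two methoxy groups.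
- **Fallback (sets out from 6, returns at 11):** the same metalation through 7, 8 and 9, quenched with allyl bromide (both substitution modes give one product) and worked up as in step 3, gives 2-allyl-3,5-dimethoxy-6-(trimethylsilyl)phenyl N-isopropylcarbamate F9. Cross-metathesis with 2-methylbut-2-ene (second-generation Grubbs catalyst, CH2Cl2, 40 °C) converts the allyl group into the prenyl group of 11.

Further compounds

F1 | step 10 | 3,5-dimethoxy-2-prenylphenyl N-isopropylcarbamate | COc1cc(OC)c(CC=C(C)C)c(OC(=O)NC(C)C)c1
F2 | step 10 | (E)-N-methoxy-N-methyl-3-[7-(methoxymethoxy)-2,2-dimethyl-2H-chromen-6-yl]prop-2-enamide | CON(C)C(=O)/C=C/c1cc2c(cc1OCOC)OC(C)(C)C=C2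
F3 | step 10 | 2-[(E)-3-(7-(methoxymethoxy)-2,2-dimethyl-2H-chromen-6-yl)prop-2-enoyl]-3,5-dimethoxy-6-prenylphenyl N-isopropylcarbamate | COc1cc(OC)c(C(=O)/C=C/c2cc3c(cc2OCOC)OC(C)(C)C=C3)c(OC(=O)NC(C)C)c1CC=C(C)C
F4 | step 11 | rac-5,7-dimethoxy-2-[7-(methoxymethoxy)-2,2-dimethyl-2H-chromen-6-yl]-8-prenylchroman-4-one | COc1cc(OC)c2c(c1CC=C(C)C)OC(c1cc3c(cc1OCOC)OC(C)(C)C=C3)CC2=O
F5 | step 11 | (2R)-5,7-dimethoxy-2-[7-(methoxymethoxy)-2,2-dimethyl-2H-chromen-6-yl]-8-prenylchroman-4-one | COc1cc(OC)c2c(c1CC=C(C)C)O[C@@H](c1cc3c(cc1OCOC)OC(C)(C)C=C3)CC2=O
F6 | step 12 | rac-5-hydroxy-7-methoxy-2-[7-(methoxymethoxy)-2,2-dimethyl-2H-chromen-6-yl]-8-prenylchroman-4-one | COc1cc(O)c2c(c1CC=C(C)C)OC(c1cc3c(cc1OCOC)OC(C)(C)C=C3)CC2=O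
F7 | step 12 | (2R)-5-hydroxy-7-methoxy-2-[7-(methoxymethoxy)-2,2-dimethyl-2H-chromen-6-yl]-8-prenylchroman-4-one | COc1cc(O)c2c(c1CC=C(C)C)O[C@@H](c1cc3c(cc1OCOC)OC(C)(C)C=C3)CC2=O
F8 | step 9 | 7-(methoxymethoxy)-2,2-dimethyl-2H-chromene-6-carbaldehyde | O=Cc1cc2c(cc1OCOC)OC(C)(C)C=C2
F9 | step 3 | 2-allyl-3,5-dimethoxy-6-(trimethylsilyl)phenyl N-isopropylcarbamate | COc1cc(OC)c([Si](C)(C)C)c(OC(=O)NC(C)C)c1CC=C
A1 | alternative 1 | 2-iodo-5-methoxybenzene-1,3-diol | COc1cc(O)c(I)c(O)c1
A2 | alternative 1 | 6-ethynyl-7-(methoxymethoxy)-2,2-dimethyl-2H-chromene | C#Cc1cc2c(cc1OCOC)OC(C)(C)C=C2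
A3 | alternative 1 | carbon monoxide | [C-]#[O+]
A4 | alternative 1 | 5-hydroxy-7-methoxy-2-[7-(methoxymethoxy)-2,2-dimethyl-2H-chromen-6-yl]-4H-chromen-4-one | COc1cc(O)c2c(c1)oc(-c1cc3c(cc1OCOC)OC(C)(C)C=C3)cc2=O
A5 | alternative 2 | 2-hydroxy-4,6-dimethoxy-3-prenylbenzaldehyde | COc1cc(OC)c(C=O)c(O)c1CC=C(C)C
A6 | alternative 2 | trimethyl orthoformate | COC(OC)OC
A7 | alternative 2 | tert-butyl[(6-ethenyl-2,2-dimethyl-2H-chromen-7-yl)oxy]dimethylsilane | C=Cc1cc2c(cc1O[Si](C)(C)C(C)(C)C)OC(C)(C)C=C2
A8 | alternative 2 | (2S,4S)-2-[7-(tert-butyldimethylsilyloxy)-2,2-dimethyl-2H-chromen-6-yl]-4,5,7-trimethoxy-8-prenylchromane (2,4-cis) | COc1cc(OC)c2c(c1CC=C(C)C)O[C@H](c1cc3c(cc1O[Si](C)(C)C(C)(C)C)OC(C)(C)C=C3)C[C@@H]2OC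
A9 | alternative 3 | (2S)-2-[7-(methoxymethoxy)-2,2-dimethyl-2H-chromen-6-yl]-5-(phenylsulfinyl)-2,3-dihydro-4H-pyran-4-one (sulfur configuration unspecified) | O=C1C(S(=O)c2ccccc2)=CO[C@H](c2cc3c(cc2OCOC)OC(C)(C)C=C3)C1
A10 | alternative 3 | [(1,3-dimethoxy-7-methylocta-1,3,6-trien-1-yl)oxy]trimethylsilane | COC(O[Si](C)(C)C)=CC(OC)=CCC=C(C)C
A11 | alternative 3 | (2S)-5-hydroxy-7-methoxy-2-[7-(methoxymethoxy)-2,2-dimethyl-2H-chromen-6-yl]-8-prenylchroman-4-one (identical with 30) | COc1cc(O)c2c(c1CC=C(C)C)O[C@H](c1cc3c(cc1OCOC)OC(C)(C)C=C3)CC2=O
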